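(Readings and results were computed for substances that don't exist; scatter was added.)

The substrate left over in the two earlier flasks was where I started, and it behaved differently at the two ends.

| flask | substrate | remark | time |
|---|---|---|---|
| east | 0.031 M | run made earlier |  |
| north | 0.50 M | run made earlier |  |
| birch | 0.025 M |  | 6.0 h |
| oak | 0.40 M |  | 6.0 h |
| alder | 0.15 M |  | 6.0 h |
| cedar | 0.030 M |  | 6.0 h |
| elm | 0.10 M |  | 6.0 h |
| larch | 0.20 M |  | 6.0 h |

| run | time / h | single ring / % | substrate / % |
|---|---|---|---|
| east | 0.833 | 13.6 | 40.6 |
| east | 2.00 | 22.2 | 18.2 |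
| east | 4.00 | 28.0 | 6.0 |
| east | 6.00 | 28.8 | 3.3 |
| north | 0.500 | 4.1 | 8.1 |
| north | 1.00 | 3.1 | 3.5 |
| north | 2.50 | 5.5 | 1.3 |
| north | 6.00 | 4.5 | 0.2 |

(readings scatter by 0.5 percentage points)

- ranking by amount of single ring, in percent of the substrate charged, from high to low, at 6.0 h (birch / oak / alder / cedar / elm / larch)
- the amount of single ring, in percent of the substrate charged of the flask you put first, at 6.0 h
- the amount of single ring, in percent of the substrate charged of the flask you put last, at 6.0 h



In the north run, 8.1% remained after 0.500 h, which, read as a second-order loss, gave a constant of 0.0126 L mol⁻¹ s⁻¹. In the east run, the tail from 18.2% to 3.3%, read as first order, gave 0.427 h⁻¹. Dividing the second by the first gave 0.00941 M, a reading with its scatter: the crossover concentration, the substrate level at which the two losses run level.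

A charge divided by this is the crowding number N, a selectivity factor for the start. I took the single ring to come from the first-order path and to stay. A dilute flask then approaches a ceiling, a crowded one shrinks as ln(N)/N, and the integral joining them is the ceiling times ln(1+N)/N. East, with N of 3.30, put the ceiling at 65.1%.

Was one number enough? North, with N of 53.2, came out at 4.89% against a reading of 4.5%, with a scatter of 0.5 percentage points, and its ring had no part in the ceiling. So I reckoned 31.8% for birch and 5.78% for oak, ranking the flasks by charge.

The forecast gave birch > cedar > elm > alder > larch > oak, on the ground that “yield falls steadily with concentration”, with 31% (29.5% to 32.5%) for birch and 5.3% (4.5% to 6.3%) for oak, both lower than mine.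

The flasks gave birch > cedar > elm > alder > larch > oak, with 33.1% in birch and 5.44% in oak, so the forecast's order stood and both its amounts were right within the tolerance, though birch lay higher than the top of the forecast's range. Oak, left ten times as long, stood at 5.50%. Cedar has N of 3.19, so the crossover gives 29.2%; the flask gave 30.5%.

    single ring ⇌ isomer of the product (K = 0.339, k = 4.06 × 10⁻⁴ s⁻¹)
    substrate + open dimer → open trimer (k = 6.40 × 10⁻⁴ L mol⁻¹ s⁻¹)
    substrate → single ring (k = 9.54 × 10⁻⁵ s⁻¹)
    open dimer → ring dimer (k = 2.88 × 10⁻⁵ s⁻¹)
    2 substrate → open dimer (k = 0.00520 L mol⁻¹ s⁻¹)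

A further flask, like oak but charged at 0.10 M, has N of 10.6, for which I reckoned 15.1%. It gave 15.4%.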